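## Retrosynthetic overview
1. Target ⇒ desilylation and 1,2-reduction at C9 of a 2-methylenecycloheptanone embedded in a trans-hydroazulene.
2. ⇒ ring expansion of a 9-ethynyl-trans-hydrindan-9-ol. C1 shifts from C9 to the inner alkyne carbon, creating the C1–C10 bond, C10=CH2 and C9=O in one step.
3. ⇒ side chain. C7–C11 comes from Mukaiyama–Michael addition of the silyl dienol ether of (E)-6-hydroxy-6-methylhept-4-en-3-one (made by cross metathesis) to a trans-hydrindadienone. C12 comes from ketone reduction, then acetylation.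
4. ⇒ cyclopentene by ring-closing metathesis (C3=C4) of a trans-2-allyl-3-isopropenylcyclohexanone. That ketone comes from conjugate addition/allylation of (R)-4-silyloxycyclohexenone (cyclohexadiene + O2, desymmetrised).
5. Ring order: six-membered carbocycle (bought as the diene) → fused cyclopentene → six-membered ring enlarged to the seven-membered ring.

Assumption: the SMILES is taken literally, which gives (1R,5S,6R,7S,9R,11R,12S). This means a trans ring fusion (H-1 α, H-5 β), 6β-OH, 7β side chain and 9α-OH. Dictyol numbering C1–C15 of the target is used as locants for all intermediates; C9 is the ketone carbon of the six-membered ring, and C10 and its CH2 arrive with the alkyne.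

## Route

Step 1
Reactants: 1 cyclohexa-1,3-diene
Product: 3 (R)-4-hydroxycyclohex-2-en-1-one, via endoperoxide 2 (not isolated)
Conditions: O2, tetraphenylporphyrin (0.1 mol %), visible light, CH2Cl2, 0 °C; then bifunctional 6'-hydroxy cinchona base of the cupreidine/cupreine type (10 mol %, the pseudoenantiomer that deprotonates the S bridgehead), rt
Reagents that add atoms: oxygen O=O
Why: Singlet-oxygen [4+2] addition gives the meso endoperoxide, and a chiral-base Kornblum–DeLaMare rearrangement removes only the bridgehead H of the S carbon, so the untouched C–O carbon becomes C6 with R configuration (desymmetrisation).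

Step 2
Reactants: 3 (R)-4-hydroxycyclohex-2-en-1-one
Product: 4 (R)-4-(tert-butyldimethylsilyloxy)cyclohex-2-en-1-one
Conditions: TBSCl, imidazole, CH2Cl2, 0 °C to rt
Reagents that add atoms: tert-butyldimethylsilyl chloride CC(C)(C)[Si](C)(C)Cl
Why: Standard silylation of a secondary alcohol that leaves C6 untouched and supplies the bulky γ-substituent that steers step 3.

Step 3
Reactants: 4 (R)-4-(tert-butyldimethylsilyloxy)cyclohex-2-en-1-one; 5 isopropenylmagnesium bromide; 6 allyl iodide
Product: 8 (2R,3S,4R)-2-allyl-4-(tert-butyldimethylsilyloxy)-3-(prop-1-en-2-yl)cyclohexan-1-one, via magnesium enolate 7 (not isolated)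
Conditions: 5 (1.3 equiv), CuBr·SMe2 (10 mol %), LiCl, THF, −78 °C; then 6 (3 equiv), DMPU, −78 to −20 °C
Reagents that add atoms: none
Why: Copper-catalysed conjugate addition followed by enolate alkylation (three-component coupling) adds the isopropenyl group anti to the C6 silyloxy group (sets C5) and the allyl group anti to the isopropenyl group (sets C1), giving the all-equatorial trans,trans ketone.

Step 4
Reactants: 8 (2R,3S,4R)-2-allyl-4-(tert-butyldimethylsilyloxy)-3-(prop-1-en-2-yl)cyclohexan-1-one
Product: 9 trans-hydrindenone (3aS,4R,7aR)-4-(tert-butyldimethylsilyloxy)-3-methyl-1,3a,4,5,6,7a-hexahydro-7H-inden-7-one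
Conditions: second-generation Grubbs catalyst (5 mol %), CH2Cl2 (5 mM), 40 °C
Reagents that add atoms: none
Why: Ring-closing metathesis of the gauche diequatorial allyl and isopropenyl groups closes the C3=C4(CH3) cyclopentene under neutral conditions, so the trans relation of C1 and C5 is carried into the ring fusion.

Step 5
Reactants: 9 trans-hydrindenone
Product: 11 (3aS,4R,7aR)-4-(tert-butyldimethylsilyloxy)-3-methyl-1,3a,4,7a-tetrahydro-7H-inden-7-one (C7=C8 enone), via lithium enolate 10 (not isolated)
Conditions: LDA, THF, −78 °C; then N-tert-butylbenzenesulfinimidoyl chloride, −78 °C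
Reagents that add atoms: none
Why: Kinetic deprotonation takes the C8 methylene rather than the C1 methine, and the Mukaiyama sulfinimidoyl chloride dehydrogenation turns that enolate into the C7=C8 enone at −78 °C without epimerising C1.

Step 6
Reactants: 12 ethyl vinyl ketone; 13 2-methylbut-3-en-2-ol
Product: 14 (E)-6-hydroxy-6-methylhept-4-en-3-one
Conditions: 13 (3 equiv), second-generation Hoveyda–Grubbs catalyst (3 mol %), CH2Cl2, 40 °C
Reagents that add atoms: none
Why: Olefin cross metathesis of an enone with an excess of a cheap tertiary allylic alcohol is E-selective and delivers C11–C15 in one piece.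

Step 7
Reactants: 14 (E)-6-hydroxy-6-methylhept-4-en-3-one; 11 C7=C8 enone
Product: 16 (1R,5S,6R,7S,11R) Michael adduct as its C9 triethylsilyl enol ether (C8=C9; 6β-OTBS; axial 7β-CH(CH3)-CO-CH=CH-C(CH3)2OTES), via silyl dienol ether 15 (not isolated)
Conditions: 14 (1.4 equiv), Et3SiOTf (3.1 equiv), Et3N (2.9 equiv), CH2Cl2, −78 to 0 °C; then 11, −78 °C; Et3N quench, Et3N-deactivated SiO2
Reagents that add atoms: triethylsilyl triflate CC[Si](CC)(CC)OS(=O)(=O)C(F)(F)F
Why: In this Mukaiyama–Michael addition the locked trans-hydrindenone is attacked axially on the β face of C7 (chair-like enol ether, cis to the equatorial 6-OTBS), through a synclinal open transition state with H-11 over the ring, the small CH3 next to C6-OTBS and the bulky C12 over C8, which gives 11R, while silyl transfer leaves C9 masked.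

Step 8
Reactants: 16 Michael adduct (C9 triethylsilyl enol ether)
Product: 18 (12S)-hydroxy ketone (C9 ketone; 12-OH; 6β-OTBS; 15-OTES; may rest partly as its C9/O12 hemiketal), via allylic alcohol 17 (not isolated)
Conditions: (S)-2-methyl-CBS-oxazaborolidine (0.3 equiv), catecholborane (2 equiv), toluene, −78 °C; then 1 M aq. citric acid, THF, 0 °C
Reagents that add atoms: none
Why: The Corey–Bakshi–Shibata reduction meets only one ketone because C9 is masked, treats the alkenyl arm as the large group, and is matched with Felkin–Anh attack (ring carbon C7 as large group), giving the 11,12-anti (12S) alcohol before mild acid frees the C9 ketone.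

Step 9
Reactants: 18 (12S)-hydroxy ketone; 19 ethynylmagnesium bromide
Product: 20 (9S)-9-ethynyl-trans-hydrindane-9,12-diol (9β-OH axial; 9α-ethynyl equatorial; 6β-OTBS; 15-OTES)
Conditions: 19 (4 equiv), LaCl3·2LiCl (1 equiv), THF, −78 to 0 °C; aqueous work-up
Reagents that add atoms: none
Why: Lanthanum-assisted 1,2-addition of the small, weakly basic acetylide avoids enolisation at C1 and comes from the α face, away from the axial C7 chain, and the new C9 centre is of no consequence because step 11 erases it.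

Step 10
Reactants: 20 9-ethynyl diol
Product: 21 (12S)-12-acetate of 20 (tertiary 9-OH free)
Conditions: Ac2O (1.5 equiv), pyridine, DMAP (5 mol %), CH2Cl2, 0 °C
Reagents that add atoms: acetic anhydride CC(=O)OC(C)=O
Why: Acylation takes the only free secondary alcohol, while the tertiary propargylic 9-OH is inert at 0 °C and O6 and O15 are silylated.

Step 11
Reactants: 21 9-ethynyl carbinol acetate
Product: 22 trans-hydroazulenone (10-methylene; C9 ketone; 6β-OTBS; 12-OAc; 15-OTES)
Conditions: [(2,4-tBu2C6H3O)3P]AuCl (5 mol %), AgSbF6 (5 mol %), 4 Å MS, CH2Cl2, 0 °C to rt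
Reagents that add atoms: none
Why: Proposed new method: a cationic, strongly π-acidic phosphite complex of monovalent gold binds the terminal alkyne and builds positive charge on its inner carbon C10, the more substituted C9–C1 σ-bond then shifts to C10 with retention at C1 (semipinacol-type 1,2-alkyl shift pushed by the OH lone pair), and protodeauration of the vinylgold gives the exocyclic methylene ketone; C=O formation (roughly 25 kcal/mol downhill), relief of trans-hydrindene strain and loss of the 1,3-diaxial C7/C9 contact take the place of the ring strain that drives the closest known reaction type, the gold-catalysed ring expansion of 1-alkynylcyclopropanols and 1-alkynylcyclobutanols to 2-alkylidenecycloalkanones, which has not been shown for an unstrained cyclohexanol.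

Step 12
Reactants: 22 trans-hydroazulenone
Product: 23 (9R)-9α-allylic alcohol (bis-silyl ether of the target)
Conditions: (S)-2-methyl-CBS-oxazaborolidine (0.5 equiv), catecholborane (2 equiv), toluene, −78 °C
Reagents that add atoms: none
Why: Corey–Bakshi–Shibata 1,2-reduction with reagent control reads the α-methylene carbon C10 as the large group and the C8 methylene as the small group, so the S catalyst gives the 9R alcohol, and the acetate and alkenes are inert at −78 °C.

Step 13
Reactants: 23 bis-silyl ether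
Product: 24 target CNP0213969.2
Conditions: HF·pyridine, pyridine, THF, 0 °C to rt
Reagents that add atoms: none
Why: Buffered fluoride desilylation removes the TES and TBS groups without touching the acetate, the allylic alcohols or any stereocentre.

## Compound list
1 | cyclohexa-1,3-diene | C1=CC=CCC1 | starting material
2 | 2,3-dioxabicyclo[2.2.2]oct-5-ene (meso endoperoxide) | C1C[C@H]2C=C[C@@H]1OO2 | intermediate
3 | (R)-4-hydroxycyclohex-2-en-1-one | O=C1CC[C@@H](O)C=C1 | intermediate
4 | (R)-4-(tert-butyldimethylsilyloxy)cyclohex-2-en-1-one | O=C1CC[C@@H](O[Si](C)(C)C(C)(C)C)C=C1 | intermediate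
5 | isopropenylmagnesium bromide | C=C(C)[Mg]Br | starting material
6 | allyl iodide | C=CCI | starting material
7 | bromomagnesium C9=C1 enolate of (3S,4R)-4-(TBSO)-3-isopropenylcyclohexanone | Br[Mg]OC1=C[C@@H](C(C)=C)[C@H](O[Si](C)(C)C(C)(C)C)CC1 | intermediate
8 | (2R,3S,4R)-2-allyl-4-(tert-butyldimethylsilyloxy)-3-(prop-1-en-2-yl)cyclohexan-1-one | O=C1CC[C@@H](O[Si](C)(C)C(C)(C)C)[C@H](C(C)=C)[C@H]1CC=C | intermediate
9 | (3aS,4R,7aR)-4-(tert-butyldimethylsilyloxy)-3-methyl-1,3a,4,5,6,7a-hexahydro-7H-inden-7-one (trans-fused) | O=C1CC[C@@H](O[Si](C)(C)C(C)(C)C)[C@@H]2C(C)=CC[C@@H]12 | intermediate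
10 | kinetic lithium C8=C9 enolate of 9 | [Li]OC1=CC[C@@H](O[Si](C)(C)C(C)(C)C)[C@@H]2C(C)=CC[C@@H]12 | intermediate
11 | (3aS,4R,7aR)-4-(tert-butyldimethylsilyloxy)-3-methyl-1,3a,4,7a-tetrahydro-7H-inden-7-one | O=C1C=C[C@@H](O[Si](C)(C)C(C)(C)C)[C@@H]2C(C)=CC[C@@H]12 | intermediate
12 | ethyl vinyl ketone (pent-1-en-3-one) | C=CC(=O)CC | starting material
13 | 2-methylbut-3-en-2-ol | C=CC(C)(C)O | starting material
14 | (E)-6-hydroxy-6-methylhept-4-en-3-one | CCC(=O)/C=C/C(C)(C)O | intermediate
15 | (2Z,4E)-6-methyl-3,6-bis(triethylsilyloxy)hepta-2,4-diene | C/C=C(/C=C/C(C)(C)O[Si](CC)(CC)CC)O[Si](CC)(CC)CC | intermediate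
16 | (1R,5S,6R,7S,11R) Michael adduct, C9 triethylsilyl enol ether, C12 enone, 6β-OTBS, 15-OTES | CC[Si](CC)(CC)OC1=C[C@@H]([C@@H](C)C(=O)/C=C/C(C)(C)O[Si](CC)(CC)CC)[C@@H](O[Si](C)(C)C(C)(C)C)[C@@H]2C(C)=CC[C@@H]12 | intermediate
17 | (12S)-allylic alcohol of 16, C9 enol ether still in place (present as its catecholborate) | CC[Si](CC)(CC)OC1=C[C@@H]([C@@H](C)[C@H](/C=C/C(C)(C)O[Si](CC)(CC)CC)O)[C@@H](O[Si](C)(C)C(C)(C)C)[C@@H]2C(C)=CC[C@@H]12 | intermediate
18 | (1R,5S,6R,7S,11R,12S)-12-hydroxy C9 ketone, 6β-OTBS, 15-OTES | O=C1C[C@@H]([C@@H](C)[C@H](/C=C/C(C)(C)O[Si](CC)(CC)CC)O)[C@@H](O[Si](C)(C)C(C)(C)C)[C@@H]2C(C)=CC[C@@H]12 | intermediate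
19 | ethynylmagnesium bromide | C#C[Mg]Br | starting material
20 | (9S)-9α-ethynyl-9β,12-diol, 6β-OTBS, 15-OTES | O[C@@]1(C#C)C[C@@H]([C@@H](C)[C@H](/C=C/C(C)(C)O[Si](CC)(CC)CC)O)[C@@H](O[Si](C)(C)C(C)(C)C)[C@@H]2C(C)=CC[C@@H]12 | intermediate
21 | 12-acetate of 20 | O[C@@]1(C#C)C[C@@H]([C@@H](C)[C@H](/C=C/C(C)(C)O[Si](CC)(CC)CC)OC(C)=O)[C@@H](O[Si](C)(C)C(C)(C)C)[C@@H]2C(C)=CC[C@@H]12 | intermediate
22 | trans-hydroazulen-9-one with 10-methylene, 6β-OTBS, 12-OAc, 15-OTES | C=C1C(=O)C[C@@H]([C@@H](C)[C@H](/C=C/C(C)(C)O[Si](CC)(CC)CC)OC(C)=O)[C@@H](O[Si](C)(C)C(C)(C)C)[C@@H]2C(C)=CC[C@@H]12 | intermediate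
23 | (9R)-9α-alcohol, 6-O-TBS and 15-O-TES ether of the target | C=C1[C@H](O)C[C@@H]([C@@H](C)[C@H](/C=C/C(C)(C)O[Si](CC)(CC)CC)OC(C)=O)[C@@H](O[Si](C)(C)C(C)(C)C)[C@@H]2C(C)=CC[C@@H]12 | intermediate
24 | CNP0213969.2, (1R,5S,6R,7S,9R,11R,12S) | C=C1[C@H](O)C[C@@H]([C@@H](C)[C@H](/C=C/C(C)(C)O)OC(C)=O)[C@@H](O)[C@@H]2C(C)=CC[C@@H]12 | target

## Count and risks
Total steps: 13. Longest linear sequence: 12 (steps 1–5 and 7–13).

**Step 11 (new ring expansion).** The risk is that, without ring strain, the 1,2-shift loses to Meyer–Schuster or Rupe pathways, or that the methylene ketone isomerises to the endocyclic enone.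

The fallback uses known chemistry only, sets out from 21 and comes back at 22. Semihydrogenation (H2, Pd/CaCO3 poisoned with Pb(OAc)2, quinoline) gives the 9-vinyl carbinol F1. Hydroxyl-directed epoxidation (VO(acac)2, t-BuOOH) gives the α-hydroxy epoxide F2, whose C10 epimers are both usable. BF3·OEt2 at −78 °C then triggers the classical semipinacol rearrangement of a 2,3-epoxy alcohol, again with migration of the more substituted C1, to the ring-enlarged β-hydroxy ketone F3. MsCl/Et3N gives the mesylate F4, and DBU eliminates it to 22.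

**Step 7 (Mukaiyama–Michael addition).** The risks are a modest C11 ratio, a formal [4+2] reaction of the silyloxydiene with the enone, and sluggish attack next to the OTBS group.

The fallback sets out from 11 and comes back at 16; it forms C12–C13 after the Michael step instead of before it. S-ethyl propanethioate (LDA, Et3SiCl) gives the geometrically defined ketene silyl thioacetal F5. This donor class contains no diene and either geometry can be made, so either C11 epimer is reachable. F5 adds to 11 (Et3SiOTf cat., −78 °C) to give the thioester enol ether F6. Separately, 2-methylbut-3-yn-2-ol is silylated to the TES ether F7 and hydrostannylated (Bu3SnH, PdCl2(PPh3)2) to the (E)-vinylstannane F8. A neutral thioester–stannane ketone synthesis (Pd2(dba)3, P(2-furyl)3, copper thiophene-2-carboxylate Cu(O2CC4H3S)) joins F6 and F8 to 16.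

**Step 12 (C9 configuration).** The risk is that the conformation of the seven-membered ring opposes the catalyst and the 9β-alcohol dominates, or that catecholborane reduces the s-cis enone in a 1,4 sense.

The fallback sets out from 22 and comes back at 23. Luche reduction (NaBH4, CeCl3·7H2O, MeOH, −78 °C) is allowed to follow the substrate bias to the 9β-alcohol F9. Mitsunobu inversion with formic acid (PPh3, DIAD) gives the 9α-formate F10. KHCO3 in MeOH then removes the formate much faster than the C12 acetate and gives 23.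

## Further compounds
F1 | step 11 | 9-vinyl carbinol (9β-OH; 12-OAc; 6β-OTBS; 15-OTES) | O[C@@]1(C=C)C[C@@H]([C@@H](C)[C@H](/C=C/C(C)(C)O[Si](CC)(CC)CC)OC(C)=O)[C@@H](O[Si](C)(C)C(C)(C)C)[C@@H]2C(C)=CC[C@@H]12
F2 | step 11 | α-hydroxy epoxide (oxiranyl at C9; C10 epimers) | O[C@@]1(C3CO3)C[C@@H]([C@@H](C)[C@H](/C=C/C(C)(C)O[Si](CC)(CC)CC)OC(C)=O)[C@@H](O[Si](C)(C)C(C)(C)C)[C@@H]2C(C)=CC[C@@H]12
F3 | step 11 | ring-enlarged 10-(hydroxymethyl) C9 ketone (C10 epimers) | OCC1C(=O)C[C@@H]([C@@H](C)[C@H](/C=C/C(C)(C)O[Si](CC)(CC)CC)OC(C)=O)[C@@H](O[Si](C)(C)C(C)(C)C)[C@@H]2C(C)=CC[C@@H]12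
F4 | step 11 | mesylate of F3 | CS(=O)(=O)OCC1C(=O)C[C@@H]([C@@H](C)[C@H](/C=C/C(C)(C)O[Si](CC)(CC)CC)OC(C)=O)[C@@H](O[Si](C)(C)C(C)(C)C)[C@@H]2C(C)=CC[C@@H]12
F5 | step 7 | 1-(ethylthio)-1-(triethylsilyloxy)prop-1-ene (CH3 cis to OSiEt3) | C/C=C(/SCC)O[Si](CC)(CC)CC
F6 | step 7 | (11R) S-ethyl thioester Michael adduct, C9 triethylsilyl enol ether | CC[Si](CC)(CC)OC1=C[C@@H]([C@@H](C)C(=O)SCC)[C@@H](O[Si](C)(C)C(C)(C)C)[C@@H]2C(C)=CC[C@@H]12
F7 | step 7 | 2-methyl-2-(triethylsilyloxy)but-3-yne | C#CC(C)(C)O[Si](CC)(CC)CC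
F8 | step 7 | (E)-tributyl[3-methyl-3-(triethylsilyloxy)but-1-enyl]stannane | CCCC[Sn](CCCC)(CCCC)/C=C/C(C)(C)O[Si](CC)(CC)CC
F9 | step 12 | 9β-alcohol (C9 epimer of 23) | C=C1[C@@H](O)C[C@@H]([C@@H](C)[C@H](/C=C/C(C)(C)O[Si](CC)(CC)CC)OC(C)=O)[C@@H](O[Si](C)(C)C(C)(C)C)[C@@H]2C(C)=CC[C@@H]12
F10 | step 12 | 9α-formate of 23 | C=C1[C@H](OC=O)C[C@@H]([C@@H](C)[C@H](/C=C/C(C)(C)O[Si](CC)(CC)CC)OC(C)=O)[C@@H](O[Si](C)(C)C(C)(C)C)[C@@H]2C(C)=CC[C@@H]12
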